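**Retrosynthetic overview**
1. Target 28 comes from the ten-membered dienol 24 by OH-directed epoxidation of the Z-C1=C10 bond and O8-angeloylation. The oxirane ring is formed last.
2. 24 comes from the monocyclic lactone 22. The ten-membered ring is closed at C9–C10 by a nickel-catalysed reductive opening of the terminal C8–C9 oxirane with the Z-alkenyl bromide at C10.
3. Enabling feature: C9 is a bare CH2 between the C8 carbinol and C10 of a cis-fused, methyl-bearing oxirane. This is a masked homoallylic alcohol C8(OH)–C9H2–C10(CH3)=C1. The Z-C4=C5 bond, the Z-C1=C10 bond and the trans-fused butyrolactone ring (O, C6, C7, C11, C12) act as three turn elements that hold C9 near C10.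
4. 22 comes from allylboration/lactonisation of Z-enal 12 with boronate 18. The butyrolactone ring is formed first, and C6 and C7 are set against C8.
5. 12 comes from pseudo-acid 1 (a temporary butenolide ring fixes Z-C4=C5), a Keck allylation (C3) and acid 6. 18 comes from (R)-glyceraldehyde acetonide 13 (C8).

Key step: step 15

Remark: germacrane numbering is used in the text (ring C1–C10, lactone carbons C11–C13, C14 on C10, C15 on C4). (2R)-2-Methylbutanoic acid 6 and angelic acid 26 are taken as purchasable.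

**Route**

Step 1
Reactants: 1 5-hydroxy-4-methylfuran-2(5H)-one
Product: 2 methyl (Z)-3-methyl-4-oxobut-2-enoate
Conditions: MeI, K2CO3, DMF, 0 °C to rt
Reagents that add atoms: iodomethane CI
Why: Carbonate opens the pseudo-acid to its (Z)-formyl carboxylate and SN2 O-alkylation of the carboxylate traps the open form, so the ring of 1 hands its cis geometry to the future C4=C5 bond.

Step 2
Reactants: 2 methyl (Z)-3-methyl-4-oxobut-2-enoate
Product: 4 (5S)-4-methyl-5-(prop-2-en-1-yl)furan-2(5H)-one, via stannyl ether 3 (not isolated)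
Conditions: allylSnBu3, Ti(OiPr)4 (10 mol %), (S)-BINOL (20 mol %), 4 Å MS, CH2Cl2, −20 °C, then rt
Reagents that add atoms: allyltributylstannane C=CC[Sn](CCCC)(CCCC)CCCC
Why: Keck asymmetric allylation, in which the (S)-BINOL–titanium Lewis acid should direct allyl transfer to the aldehyde face that gives the S carbinol (C3), and the cis-placed tin alkoxide lactonises at once, which locks the Z alkene in a temporary butenolide ring.

Step 3
Reactants: 4 (5S)-4-methyl-5-(prop-2-en-1-yl)furan-2(5H)-one
Product: 5 (2Z,4S)-4-hydroxy-N-methoxy-N,3-dimethylhepta-2,6-dienamide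
Conditions: MeNH(OMe)·HCl, Me3Al, CH2Cl2, 0 °C to rt; Rochelle salt work-up
Reagents that add atoms: N,O-dimethylhydroxylamine hydrochloride CNOC.Cl
Why: Aluminium-amide aminolysis of a lactone (Weinreb amide formation) breaks only the acyl C–O bond, so C3 and the Z geometry are untouched and C6 sits at a level that stops at the aldehyde on reduction.

Step 4
Reactants: 5 (2Z,4S)-4-hydroxy-N-methoxy-N,3-dimethylhepta-2,6-dienamide; 6 (2R)-2-methylbutanoic acid
Product: 7 (4S,5Z)-7-[methoxy(methyl)amino]-5-methyl-7-oxohepta-1,5-dien-4-yl (2R)-2-methylbutanoate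
Conditions: DCC, DMAP (cat.), CH2Cl2, 0 °C to rt
Reagents that add atoms: none
Why: Steglich esterification acylates the only hydroxyl group with retention at C3, should not epimerise the alpha centre of 6 at low temperature, and blocks relactonisation.

Step 5
Reactants: 7 (4S,5Z)-7-[methoxy(methyl)amino]-5-methyl-7-oxohepta-1,5-dien-4-yl (2R)-2-methylbutanoate
Product: 9 (2Z,4S)-1-[methoxy(methyl)amino]-3-methyl-1,6-dioxohex-2-en-4-yl (2R)-2-methylbutanoate, via ozonide 8 (not isolated)
Conditions: O3, CH2Cl2, Sudan Red 7B, −78 °C; then Me2S, −78 °C to rt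
Reagents that add atoms: ozone [O-][O+]=O
Why: Ozonolysis with reductive work-up should cleave the electron-rich monosubstituted alkene well before the conjugated trisubstituted double bond, with the dye marking the end point.

Step 6
Reactants: 9 (2Z,4S)-1-[methoxy(methyl)amino]-3-methyl-1,6-dioxohex-2-en-4-yl (2R)-2-methylbutanoate
Product: 10 (2Z,4S)-7,7-dibromo-1-[methoxy(methyl)amino]-3-methyl-1-oxohepta-2,6-dien-4-yl (2R)-2-methylbutanoate
Conditions: CBr4, PPh3, CH2Cl2, 0 °C
Reagents that add atoms: carbon tetrabromide BrC(Br)(Br)Br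
Why: Ramirez dibromo-olefination runs under non-basic conditions, which avoids beta-elimination of the acyloxy group from aldehyde 9.

Step 7
Reactants: 10 (2Z,4S)-7,7-dibromo-1-[methoxy(methyl)amino]-3-methyl-1-oxohepta-2,6-dien-4-yl (2R)-2-methylbutanoate
Product: 11 (2Z,4S,6Z)-7-bromo-1-[methoxy(methyl)amino]-3-methyl-1-oxoocta-2,6-dien-4-yl (2R)-2-methylbutanoate
Conditions: Me2Zn, PdCl2(DPEphos) (5 mol %), THF, 0 °C to rt
Reagents that add atoms: dimethylzinc C[Zn]C
Why: Negishi coupling of a 1,1-dibromoalkene is trans-selective because zerovalent palladium inserts into the less hindered C–Br bond anti to the chain, so methyl ends up trans and bromine stays cis to C2 (Z-alkenyl bromide).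

Step 8
Reactants: 11 (2Z,4S,6Z)-7-bromo-1-[methoxy(methyl)amino]-3-methyl-1-oxoocta-2,6-dien-4-yl (2R)-2-methylbutanoate
Product: 12 (2Z,4S,6Z)-7-bromo-3-methyl-1-oxoocta-2,6-dien-4-yl (2R)-2-methylbutanoate
Conditions: i-Bu2AlH (1.1 equiv), THF, −78 °C; Rochelle salt work-up
Reagents that add atoms: none
Why: Weinreb amide reduction stops at the chelated tetrahedral aluminate, which frees the Z-enal only on work-up, and the hindered secondary ester reacts more slowly at −78 °C.

Step 9
Reactants: 13 (4R)-2,2-dimethyl-1,3-dioxolane-4-carbaldehyde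
Product: 14 (4S)-4-(2,2-dibromoethenyl)-2,2-dimethyl-1,3-dioxolane
Conditions: CBr4, PPh3, CH2Cl2, 0 °C
Reagents that add atoms: carbon tetrabromide BrC(Br)(Br)Br
Why: Ramirez olefination (first half of the Corey–Fuchs sequence) is neutral and fast, so the epimerisable alpha-oxygenated centre (future C8) is kept.

Step 10
Reactants: 14 (4S)-4-(2,2-dibromoethenyl)-2,2-dimethyl-1,3-dioxolane
Product: 16 methyl 3-[(4S)-2,2-dimethyl-1,3-dioxolan-4-yl]prop-2-ynoate, via lithium acetylide 15 (not isolated)
Conditions: n-BuLi (2.1 equiv), THF, −78 °C; then ClCO2Me, −78 to 0 °C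
Reagents that add atoms: methyl chloroformate COC(=O)Cl
Why: Corey–Fuchs alkyne formation (bromine–lithium exchange, Fritsch–Buttenberg–Wiechell shift, deprotonation) followed by C-acylation of the acetylide does not touch the stereocentre.

Step 11
Reactants: 16 methyl 3-[(4S)-2,2-dimethyl-1,3-dioxolan-4-yl]prop-2-ynoate
Product: 18 methyl (2Z)-3-[(4S)-2,2-dimethyl-1,3-dioxolan-4-yl]-2-[(4,4,5,5-tetramethyl-1,3,2-dioxaborolan-2-yl)methyl]prop-2-enoate, via alkenylalane 17 (not isolated)
Conditions: i-Bu2AlH, HMPA, THF, 0 °C; then ICH2Bpin, 0 °C to rt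
Reagents that add atoms: 2-(iodomethyl)-4,4,5,5-tetramethyl-1,3,2-dioxaborolane ICB1OC(C)(C)C(C)(C)O1
Why: Syn-hydroalumination of the ynoate puts aluminium on the ester-bearing carbon, and the alkenylalane is homologated by ICH2Bpin through a boron ate complex and 1,2-shift (Matteson-type) with retention, which gives the boronate whose dioxolane is trans to CH2B.

Step 12
Reactants: 12 (2Z,4S,6Z)-7-bromo-3-methyl-1-oxoocta-2,6-dien-4-yl (2R)-2-methylbutanoate; 18 methyl (2Z)-3-[(4S)-2,2-dimethyl-1,3-dioxolan-4-yl]-2-[(4,4,5,5-tetramethyl-1,3,2-dioxaborolan-2-yl)methyl]prop-2-enoate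
Product: 20 (1Z,3S,5Z)-6-bromo-1-{(2R,3S)-3-[(4S)-2,2-dimethyl-1,3-dioxolan-4-yl]-4-methylidene-5-oxooxolan-2-yl}-2-methylhepta-1,5-dien-3-yl (2R)-2-methylbutanoate (trans-lactone), via pinacol borate 19 (not isolated)
Conditions: Sc(OTf)3 (10 mol %), toluene, 0 °C to rt; then PPTS (cat.), 40 °C
Reagents that add atoms: none
Why: Lewis acid-catalysed allylboration through a closed chair transition state, in which the boronate with C8 trans to CH2B acts like an E-crotyl reagent and should give the 6,7-anti adduct (trans-lactone after lactonisation), while allylic 1,3-strain with the cis ester holds H8 in the alkene plane so that the aldehyde should attack C7 anti to the C8–C9 bond, which sets C6 and C7 relative to C8.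

Step 13
Reactants: 20 trans-lactone acetonide
Product: 21 (1Z,3S,5Z)-6-bromo-1-{(2R,3R)-3-[(1S)-1,2-dihydroxyethyl]-4-methylidene-5-oxooxolan-2-yl}-2-methylhepta-1,5-dien-3-yl (2R)-2-methylbutanoate
Conditions: AcOH/H2O 4:1, 40 °C
Reagents that add atoms: none
Why: Mild acid-catalysed acetal hydrolysis frees the C8,C9-diol and should leave the esters, the lactone position and both Z alkenes alone.

Step 14
Reactants: 21 diol lactone
Product: 22 (1Z,3S,5Z)-6-bromo-2-methyl-1-{(2R,3S)-4-methylidene-3-[(2S)-oxiran-2-yl]-5-oxooxolan-2-yl}hepta-1,5-dien-3-yl (2R)-2-methylbutanoate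
Conditions: PPh3, DIAD, toluene, 0 to 60 °C
Reagents that add atoms: none
Why: Mitsunobu cyclodehydration of a 1,2-diol activates the less hindered primary C9–OH and the C8 oxygen displaces it (3-exo-tet), so C8 keeps its configuration and the neutral medium avoids base-induced lactone migration to O8.

Step 15
Reactants: 22 oxirane/alkenyl bromide lactone
Product: 24 (3S,6R,7R,8R)-8-hydroxy-3-[(2R)-2-methylbutanoyloxy]germacra-1(10)Z,4Z,11(13)-trien-12,6-olide, via iodohydrin 23 (not isolated)
Conditions: NiBr2(dme) (20 mol %), 4,4'-di-tert-butyl-2,2'-bipyridine (20 mol %), NaI (50 mol %), Et3N·HCl (1.2 equiv), Mn powder (3 equiv), DMPU, 25 °C, 22 added by syringe pump (final 2 mM)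
Reagents that add atoms: none
Why: Proposed new method: iodide, buffered by Et3N·HCl, opens the oxirane of 22 by SN2 attack at the unhindered C9H2 to give iodohydrin 23 in low stationary concentration, zerovalent nickel inserts into the C10–Br bond with retention of the Z geometry, a monovalent nickel species abstracts iodine from 23, the primary C9 radical is captured at the alkenylnickel centre and reductive elimination from trivalent nickel forms C9–C10, after which Mn returns the catalyst to the zerovalent state. The closest known reaction type is the intermolecular nickel/bipyridine reductive cross-electrophile coupling of terminal epoxides with aryl or alkenyl halides under iodide co-catalysis, which gives the linear alcohol and tolerates esters and free hydroxyl groups; its use for a medium-ring closure is the new element. The ten-membered carbocycle, the only ring closed here, forms in a formal 10-endo-tet opening of the oxirane, realised as radical capture to an eleven-membered nickelacycle that contracts by one atom on reductive elimination. No new stereocentre arises: C8 keeps its configuration because only the C9–O bond breaks, and the Z-C1=C10 geometry, which later becomes the cis relation of C2 and C9 on the oxirane, is transferred from the bromide. The step needs ring closure to beat dimerisation, attack at C9 and not C8, and survival of the C11=C13 acrylate unit and of the allylic C3–O and C6–O bonds. These should be secured by slow addition into a dilute catalyst pool, by the steric bias of iodide for the CH2 terminus, by the three turn elements (Z-C4=C5, Z-alkenyl bromide, trans-lactone ring) that hold C9 near C10, by the faster insertion of nickel into the C(sp2)–Br bond than into hindered secondary allylic esters, and by the fact that the C9 radical could reach C11=C13 only in slow 4-exo or 5-endo modes.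

Step 16
Reactants: 24 ten-membered dienol
Product: 25 (1R,3S,6R,7R,8R,10S)-1,10-epoxy-8-hydroxy-3-[(2R)-2-methylbutanoyloxy]germacra-4Z,11(13)-dien-12,6-olide
Conditions: VO(acac)2 (5 mol %), t-BuOOH (decane), CH2Cl2, 0 °C
Reagents that add atoms: tert-butyl hydroperoxide CC(C)(C)OO
Why: Hydroxyl-directed vanadium-catalysed epoxidation of a homoallylic alcohol, in which the C8 vanadate delivers oxygen through a chair-like transition state where allylic 1,3-strain of the Z alkene keeps C1 anti to C8, so the new oxygen should end up 1,3-syn to O8 (1R,10S), the suprafacial addition turns the Z geometry into the cis-fused oxirane, and the electron-poor C4=C5 and C11=C13 bonds stay inert.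

Step 17
Reactants: 25 epoxy alcohol; 26 angelic acid [(Z)-2-methylbut-2-enoic acid]
Product: 28 target CNP0108431.1, (1R,3S,6R,7R,8R,10S)-8-angeloyloxy-1,10-epoxy-3-[(2R)-2-methylbutanoyloxy]germacra-4Z,11(13)-dien-12,6-olide, via mixed anhydride 27 (not isolated)
Conditions: 2,4,6-trichlorobenzoyl chloride, Et3N, toluene, rt; then 25, toluene, 80 °C
Reagents that add atoms: none
Why: Yamaguchi-type mixed-anhydride esterification run without a nucleophilic catalyst acylates O8 with retention at C8 and should avoid the addition–elimination path that turns angelates into tiglates.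

**Compound list**
1 | 5-hydroxy-4-methylfuran-2(5H)-one | CC1=CC(=O)OC1O | starting material
2 | methyl (Z)-3-methyl-4-oxobut-2-enoate | COC(=O)/C=C(/C)C=O | intermediate
3 | methyl (2Z,4S)-3-methyl-4-(tributylstannyloxy)hepta-2,6-dienoate | COC(=O)/C=C(/C)[C@@H](O[Sn](CCCC)(CCCC)CCCC)CC=C | intermediate
4 | (5S)-4-methyl-5-(prop-2-en-1-yl)furan-2(5H)-one | CC1=CC(=O)O[C@H]1CC=C | intermediate
5 | (2Z,4S)-4-hydroxy-N-methoxy-N,3-dimethylhepta-2,6-dienamide | CON(C)C(=O)/C=C(/C)[C@@H](O)CC=C | intermediate
6 | (2R)-2-methylbutanoic acid | CC[C@@H](C)C(=O)O | starting material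
7 | (4S,5Z)-7-[methoxy(methyl)amino]-5-methyl-7-oxohepta-1,5-dien-4-yl (2R)-2-methylbutanoate | CON(C)C(=O)/C=C(/C)[C@@H](OC(=O)[C@H](C)CC)CC=C | intermediate
8 | 1,2,4-trioxolane (ozonide) of 7, mixture at the ozonide carbon | CON(C)C(=O)/C=C(/C)[C@@H](OC(=O)[C@H](C)CC)CC1OCOO1 | intermediate
9 | (2Z,4S)-1-[methoxy(methyl)amino]-3-methyl-1,6-dioxohex-2-en-4-yl (2R)-2-methylbutanoate | CON(C)C(=O)/C=C(/C)[C@@H](OC(=O)[C@H](C)CC)CC=O | intermediate
10 | (2Z,4S)-7,7-dibromo-1-[methoxy(methyl)amino]-3-methyl-1-oxohepta-2,6-dien-4-yl (2R)-2-methylbutanoate | CON(C)C(=O)/C=C(/C)[C@@H](OC(=O)[C@H](C)CC)CC=C(Br)Br | intermediate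
11 | (2Z,4S,6Z)-7-bromo-1-[methoxy(methyl)amino]-3-methyl-1-oxoocta-2,6-dien-4-yl (2R)-2-methylbutanoate | CON(C)C(=O)/C=C(/C)[C@@H](OC(=O)[C@H](C)CC)C/C=C(/C)Br | intermediate
12 | (2Z,4S,6Z)-7-bromo-3-methyl-1-oxoocta-2,6-dien-4-yl (2R)-2-methylbutanoate | O=C/C=C(/C)[C@@H](OC(=O)[C@H](C)CC)C/C=C(/C)Br | intermediate
13 | (4R)-2,2-dimethyl-1,3-dioxolane-4-carbaldehyde | O=C[C@H]1COC(C)(C)O1 | starting material
14 | (4S)-4-(2,2-dibromoethenyl)-2,2-dimethyl-1,3-dioxolane | BrC(Br)=C[C@H]1COC(C)(C)O1 | intermediate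
15 | lithium acetylide of (4S)-4-ethynyl-2,2-dimethyl-1,3-dioxolane | [Li]C#C[C@H]1COC(C)(C)O1 | intermediate
16 | methyl 3-[(4S)-2,2-dimethyl-1,3-dioxolan-4-yl]prop-2-ynoate | COC(=O)C#C[C@H]1COC(C)(C)O1 | intermediate
17 | methyl 2-(diisobutylalumanyl)-3-[(4S)-2,2-dimethyl-1,3-dioxolan-4-yl]prop-2-enoate, dioxolane cis to the ester | COC(=O)/C([Al](CC(C)C)CC(C)C)=C\[C@H]1COC(C)(C)O1 | intermediate
18 | methyl (2Z)-3-[(4S)-2,2-dimethyl-1,3-dioxolan-4-yl]-2-[(4,4,5,5-tetramethyl-1,3,2-dioxaborolan-2-yl)methyl]prop-2-enoate | COC(=O)/C(CB1OC(C)(C)C(C)(C)O1)=C\[C@H]2COC(C)(C)O2 | intermediate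
19 | pinacol borate of the open 6,7-anti hydroxy ester | C=C(C(=O)OC)[C@H]([C@H]1COC(C)(C)O1)[C@H](OB2OC(C)(C)C(C)(C)O2)/C=C(/C)[C@@H](OC(=O)[C@H](C)CC)C/C=C(/C)Br | intermediate
20 | (1Z,3S,5Z)-6-bromo-1-{(2R,3S)-3-[(4S)-2,2-dimethyl-1,3-dioxolan-4-yl]-4-methylidene-5-oxooxolan-2-yl}-2-methylhepta-1,5-dien-3-yl (2R)-2-methylbutanoate | C=C1C(=O)O[C@H](/C=C(/C)[C@@H](OC(=O)[C@H](C)CC)C/C=C(/C)Br)[C@H]1[C@H]2COC(C)(C)O2 | intermediate
21 | (1Z,3S,5Z)-6-bromo-1-{(2R,3R)-3-[(1S)-1,2-dihydroxyethyl]-4-methylidene-5-oxooxolan-2-yl}-2-methylhepta-1,5-dien-3-yl (2R)-2-methylbutanoate | C=C1C(=O)O[C@H](/C=C(/C)[C@@H](OC(=O)[C@H](C)CC)C/C=C(/C)Br)[C@H]1[C@H](O)CO | intermediate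
22 | (1Z,3S,5Z)-6-bromo-2-methyl-1-{(2R,3S)-4-methylidene-3-[(2S)-oxiran-2-yl]-5-oxooxolan-2-yl}hepta-1,5-dien-3-yl (2R)-2-methylbutanoate | C=C1C(=O)O[C@H](/C=C(/C)[C@@H](OC(=O)[C@H](C)CC)C/C=C(/C)Br)[C@H]1[C@H]2CO2 | intermediate
23 | (1Z,3S,5Z)-6-bromo-1-{(2R,3R)-3-[(1S)-1-hydroxy-2-iodoethyl]-4-methylidene-5-oxooxolan-2-yl}-2-methylhepta-1,5-dien-3-yl (2R)-2-methylbutanoate | C=C1C(=O)O[C@H](/C=C(/C)[C@@H](OC(=O)[C@H](C)CC)C/C=C(/C)Br)[C@H]1[C@H](O)CI | intermediate
24 | (3S,6R,7R,8R)-8-hydroxy-3-[(2R)-2-methylbutanoyloxy]germacra-1(10)Z,4Z,11(13)-trien-12,6-olide | C=C1C(=O)O[C@@H]2/C=C(/C)[C@@H](OC(=O)[C@H](C)CC)C/C=C(/C)C[C@@H](O)[C@@H]12 | intermediate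
25 | (1R,3S,6R,7R,8R,10S)-1,10-epoxy-8-hydroxy-3-[(2R)-2-methylbutanoyloxy]germacra-4Z,11(13)-dien-12,6-olide | C=C1C(=O)O[C@@H]2/C=C(/C)[C@@H](OC(=O)[C@H](C)CC)C[C@H]3O[C@@]3(C)C[C@@H](O)[C@@H]12 | intermediate
26 | angelic acid, (Z)-2-methylbut-2-enoic acid | C/C=C(/C)C(=O)O | starting material
27 | angelic 2,4,6-trichlorobenzoic anhydride | C/C=C(/C)C(=O)OC(=O)c1c(Cl)cc(Cl)cc1Cl | intermediate
28 | CNP0108431.1, (1R,3S,6R,7R,8R,10S)-8-angeloyloxy-1,10-epoxy-3-[(2R)-2-methylbutanoyloxy]germacra-4Z,11(13)-dien-12,6-olide | C=C1C(=O)O[C@@H]2/C=C(/C)[C@@H](OC(=O)[C@H](C)CC)C[C@H]3O[C@@]3(C)C[C@@H](OC(=O)/C(C)=C\C)[C@@H]12 | target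

**Step count**
Total step count: 17.
Longest linear sequence: 14 (steps 1–8 and 12–17).

**Steps most likely to fail**

1. Step 15.
- What may go wrong: intermolecular coupling and oligomerisation may outrun ring closure. The iodohydrin may lose iodide and hydroxide reductively. The alkenyl bromide may be hydrodehalogenated. Nickel may be tied up by the acrylate unit.
- Fallback (known chemistry, sets out from 7, comes back at 24): the ring is closed at C1=C10 by metathesis, and C9–C10 is made beforehand between two molecules.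
- i-Bu2AlH reduction of 7 at −78 °C gives the allyl-terminated Z-enal F1.
- Union of F1 with 18 under the conditions of step 12 gives the lactone acetonide F2.
- AcOH/H2O then gives the diol F3, and PPh3/DIAD gives the oxirane F4.
- The established intermolecular nickel/iodide reductive coupling of this terminal oxirane with 2-bromopropene (NiBr2(dme), 2,2'-bipyridine, NaI, Et3N·HCl, Mn, DMPU) gives the methallyl carbinol F5.
- Ring-closing metathesis of F5 with the second-generation Hoveyda–Grubbs catalyst in dilute toluene should close the trisubstituted C1=C10 bond with the Z geometry favoured in a ten-membered ring and deliver 24.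

2. Step 12.
- What may go wrong: facial selectivity at C7 relative to C8 may be poor. The hindered, ester-deactivated boronate may also react sluggishly, with gradual Z-to-E drift of the enal.
- Fallback (sets out from 12 and 18, comes back at 20): stereocontrol is taken away from the C8 centre and handed to an external chiral source.
- The union is run as a chiral Brønsted acid-catalysed allylboration with 3,3'-bis(2,4,6-triisopropylphenyl)-1,1'-binaphthyl-2,2'-diyl hydrogen phosphate.
- This catalyst binds the boronate oxygen and the formyl hydrogen and fixes the aldehyde face, and the chair relays that face to C7.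
- Both antipodes of the acid are tried to find the pairing matched with C8.
- PPTS then closes the lactone. This fallback makes no new compound (F0).

3. Step 16.
- What may go wrong: oxygen delivery to the wrong face of C1=C10 if the macrocycle cannot adopt the directing chair. Slow turnover may also bring acid-induced transannular opening of the product oxirane.
- Fallback (sets out from 24, comes back at 28): the order of the last two steps is reversed and the face is chosen by the reagent.
- 24 is first acylated with mixed anhydride 27 as in step 17 to give the 8-O-angeloyl triene F6.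
- F6 is then submitted to Shi epoxidation: 1,2:4,5-di-O-isopropylidene-β-D-erythro-2,3-hexodiulo-2,6-pyranose from D-fructose, Oxone (2KHSO5·KHSO4·K2SO4), K2CO3 buffer, MeCN/dimethoxymethane/H2O, 0 °C.
- The spiro transition state for a trisubstituted alkene predicts the 1R,10S oxirane, and the dioxirane should ignore the electron-poor alkenes. This gives 28 directly.

**Further compounds**
F1 | step 15 | (2Z,4S)-3-methyl-1-oxohepta-2,6-dien-4-yl (2R)-2-methylbutanoate | O=C/C=C(/C)[C@@H](OC(=O)[C@H](C)CC)CC=C
F2 | step 15 | (1Z,3S)-1-{(2R,3S)-3-[(4S)-2,2-dimethyl-1,3-dioxolan-4-yl]-4-methylidene-5-oxooxolan-2-yl}-2-methylhexa-1,5-dien-3-yl (2R)-2-methylbutanoate | C=C1C(=O)O[C@H](/C=C(/C)[C@@H](OC(=O)[C@H](C)CC)CC=C)[C@H]1[C@H]2COC(C)(C)O2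
F3 | step 15 | (1Z,3S)-1-{(2R,3R)-3-[(1S)-1,2-dihydroxyethyl]-4-methylidene-5-oxooxolan-2-yl}-2-methylhexa-1,5-dien-3-yl (2R)-2-methylbutanoate | C=C1C(=O)O[C@H](/C=C(/C)[C@@H](OC(=O)[C@H](C)CC)CC=C)[C@H]1[C@H](O)CO
F4 | step 15 | (1Z,3S)-2-methyl-1-{(2R,3S)-4-methylidene-3-[(2S)-oxiran-2-yl]-5-oxooxolan-2-yl}hexa-1,5-dien-3-yl (2R)-2-methylbutanoate | C=C1C(=O)O[C@H](/C=C(/C)[C@@H](OC(=O)[C@H](C)CC)CC=C)[C@H]1[C@H]2CO2
F5 | step 15 | (1Z,3S)-1-{(2R,3R)-3-[(1R)-1-hydroxy-3-methylbut-3-en-1-yl]-4-methylidene-5-oxooxolan-2-yl}-2-methylhexa-1,5-dien-3-yl (2R)-2-methylbutanoate | C=C1C(=O)O[C@H](/C=C(/C)[C@@H](OC(=O)[C@H](C)CC)CC=C)[C@H]1[C@H](O)CC(C)=C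
F0 | step 12 | none | none
F6 | step 16 | (3S,6R,7R,8R)-8-angeloyloxy-3-[(2R)-2-methylbutanoyloxy]germacra-1(10)Z,4Z,11(13)-trien-12,6-olide | C=C1C(=O)O[C@@H]2/C=C(/C)[C@@H](OC(=O)[C@H](C)CC)C/C=C(/C)C[C@@H](OC(=O)/C(C)=C\C)[C@@H]12
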